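**Plan**

Ring A is numbered C1 (sulfatoethyl carbon), C2 (H), C3 and C4 (OH), C5 (Br), C6 (carbon bearing the bridge CH2); ring B is the 2,3-dibromo-4,5-dihydroxyphenyl ring.
Backwards, the sulfate S–O bond, the four phenolic O–Si bonds and the ring A C5–Br bond (from C5–SiMe3) are cut, and the bridge CH2 is tied to the chain oxygen as a 1-arylisochroman.
Ring A is then cut at C2–C3, C3–C4, C4–C5 and C1–C6: the vicinal oxygen-bearing carbons C3/C4 are two CO, and the ortho pair C1/C6 with the pyran tether is an ether-linked 1,7-diyne.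
Forwards, ring B is completed first from vanillin, the diyne is joined by acetylide addition and propargylic etherification, and ring A and the pyran ring then form together in the ruthenium carbonylation.
The pyran ring is opened reductively to the CH2 bridge and hydroxyethyl chain, which is sulfated before all phenols are freed.
The target is achiral; the one benzylic stereocentre is made racemic in step 4 and erased in step 8.

Key step: step 6

Assumption: the target is taken as the free alkyl hydrogen sulfate as drawn; because such acids hydrolyse in warm aqueous acid, it is released from its pyridinium salt only at the end, cold, on an acidic resin.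

**Route**

Step 1
Reactants: 1 vanillin
Product: 3 2,3-dibromo-4-hydroxy-5-methoxybenzaldehyde, via 5-bromovanillin 2 (not isolated)
Conditions: Br2 (1.05 equiv), AcOH, rt; then Fe powder (cat.), Br2 (1.2 equiv), 60 °C
Reagents that add atoms: bromine, BrBr
Why: Electrophilic aromatic bromination, in which the first bromine should enter ortho to the free phenol and the second, assisted by FeBr3 formed in the flask, para to the methoxy group, the only remaining position activated in a para sense by an oxygen donor.

Step 2
Reactants: 3 2,3-dibromo-4-hydroxy-5-methoxybenzaldehyde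
Product: 4 2,3-dibromo-4,5-dihydroxybenzaldehyde
Conditions: BBr3, CH2Cl2, –78 °C → rt; H2O
Reagents that add atoms: none
Why: Lewis acid cleavage of an aryl methyl ether (BBr3 demethylation), which the aldehyde and the aryl bromides should tolerate at low temperature.

Step 3
Reactants: 4 2,3-dibromo-4,5-dihydroxybenzaldehyde
Product: 5 2,3-dibromo-4,5-bis(tert-butyldimethylsilyloxy)benzaldehyde
Conditions: TBSCl (2.5 equiv), imidazole, DMAP (cat.), DMF, rt
Reagents that add atoms: tert-butyldimethylsilyl chloride, CC(C)(C)[Si](C)(C)Cl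
Why: Imidazole-promoted silylation of both phenols, chosen so that ring B carries the same silyl ethers that step 6 places on ring A and one fluoride step can later free all four phenols.

Step 4
Reactants: 5 2,3-dibromo-4,5-bis(tert-butyldimethylsilyloxy)benzaldehyde; 6 trimethylsilylacetylene
Product: 7 racemic 1-[2,3-dibromo-4,5-bis(tert-butyldimethylsilyloxy)phenyl]-3-(trimethylsilyl)prop-2-yn-1-ol
Conditions: 6 (1.2 equiv), n-BuLi (1.1 equiv), THF, –78 °C; then 5, –78 → 0 °C; aq NH4Cl
Reagents that add atoms: none
Why: 1,2-addition of a lithium acetylide to an aldehyde, the acetylide being too weak a base for bromine–lithium exchange, and the new stereocentre is formed racemic, which is immaterial because step 8 erases it.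

Step 5
Reactants: 7 racemic 1-[2,3-dibromo-4,5-bis(tert-butyldimethylsilyloxy)phenyl]-3-(trimethylsilyl)prop-2-yn-1-ol; 8 but-3-yn-1-ol
Product: 9 racemic [3-(but-3-yn-1-yloxy)-3-[2,3-dibromo-4,5-bis(tert-butyldimethylsilyloxy)phenyl]prop-1-yn-1-yl]trimethylsilane (the ether-tethered 1,7-diyne)
Conditions: p-TsOH·H2O (5 mol%), 8 (3 equiv), MeCN, rt
Reagents that add atoms: none
Why: Brønsted acid-catalysed propargylic substitution (SN1 etherification), in which the cation stabilised by the para-silyloxy aryl ring and the silylalkyne should be captured by the excess primary alcohol.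

Step 6
Reactants: 9 racemic ether-tethered 1,7-diyne; 10 carbon monoxide (two molecules per diyne); 11 tert-butyldimethylsilane (two molecules per diyne)
Product: 12 racemic 1-[2,3-dibromo-4,5-bis(tert-butyldimethylsilyloxy)phenyl]-6,7-bis(tert-butyldimethylsilyloxy)-8-(trimethylsilyl)isochroman
Conditions: Ru3(CO)12 (4 mol%), PCy3 (8 mol%), t-BuMe2SiH (4 equiv), CO (50 atm), MeCN, 140 °C
Reagents that add atoms: carbon monoxide, [C-]#[O+]; tert-butyldimethylsilane, C[SiH](C)C(C)(C)C
Why: Proposed new method: zerovalent ruthenium carbonyl adds the Si–H bonds of two molecules of 11, two CO ligands are O-silylated and coupled to a bis(silyloxy)alkyne ligand, the two alkynes of 9 form a ruthenacyclopentadiene that takes up this two-carbon unit, and reductive elimination should release the arene, so that one diyne, two CO and two silanes give 12 and one H2. The closest known reaction type is the Ru3(CO)12/hydrosilane/CO conversion of 1,6-diynes into bicyclic catechol bis(silyl ethers), extended here to an oxygen-tethered 1,7-diyne with one silylated terminus and aryl bromides. Ring A closes as a metal-templated (2+2+1+1) benzannulation, formally a (2+2+2) cyclotrimerisation with the CO-derived alkyne, forming C2–C3, C3–C4, C4–C5 and C1–C6, and the pyran ring closes as the six-membered tether ring when the diyne couples oxidatively at ruthenium (the C1–C6 bond). No stereocentre is created and the benzylic one stays racemic. Regiochemistry is fixed by connectivity, since the tethered alkyne carbons must become C1 and C6 and the H and SiMe3 termini C2 and C5. The selectivity needed is carbonylative cyclisation over hydrosilylation of the terminal alkyne, which high CO pressure, the bulky silane and the aryl-substituted tether (favouring the folded diyne) should secure, while aryl C–Br bonds are not expected to add to ruthenium carbonyls under these conditions.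

Step 7
Reactants: 12 racemic 8-(trimethylsilyl)isochroman
Product: 13 racemic 8-bromo-1-[2,3-dibromo-4,5-bis(tert-butyldimethylsilyloxy)phenyl]-6,7-bis(tert-butyldimethylsilyloxy)isochroman
Conditions: NBS (1.05 equiv), MeCN, 0 °C, dark
Reagents that add atoms: N-bromosuccinimide, O=C1CCC(=O)N1Br
Why: Electrophilic ipso-bromodesilylation, in which attack at the silicon-bearing carbon gives a β-silyl-stabilised arenium ion, so bromine should replace SiMe3 at isochroman C8 (ring A C5) far faster than it substitutes the C5–H, while the twice-brominated ring B is deactivated.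

Step 8
Reactants: 13 racemic 8-bromoisochroman
Product: 14 2-[3-bromo-2-[2,3-dibromo-4,5-bis(tert-butyldimethylsilyloxy)benzyl]-4,5-bis(tert-butyldimethylsilyloxy)phenyl]ethanol
Conditions: Et3SiH (5 equiv), TFA (10 equiv), CH2Cl2, –20 → 0 °C; aq NaHCO3
Reagents that add atoms: none
Why: Ionic hydrogenation, in which protonation of the ring oxygen ionises the doubly benzylic C–O bond to a diarylmethyl cation stabilised by a para-silyloxy group on each ring, and Et3SiH should reduce it irreversibly to the CH2 bridge, erasing the stereocentre and freeing the hydroxyethyl chain.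

Step 9
Reactants: 14 tetrasilylated hydroxyethyl diarylmethane
Product: 15 pyridinium 2-[3-bromo-2-[2,3-dibromo-4,5-bis(tert-butyldimethylsilyloxy)benzyl]-4,5-bis(tert-butyldimethylsilyloxy)phenyl]ethyl sulfate
Conditions: SO3·pyridine (3 equiv), pyridine, rt
Reagents that add atoms: sulfur trioxide–pyridine complex, O=S(=O)([O-])[n+]1ccccc1
Why: O-sulfation of a primary alcohol with the SO3·pyridine complex, selective because every phenol is still masked as its silyl ether.

Step 10
Reactants: 15 pyridinium tetrasilylated alkyl sulfate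
Product: 17 2-[3-bromo-2-(2,3-dibromo-4,5-dihydroxybenzyl)-4,5-dihydroxyphenyl]ethyl hydrogen sulfate (target), via pyridinium tetraphenol sulfate 16 (not isolated)
Conditions: HF·pyridine, pyridine/THF, 0 °C → rt; evaporate; then polystyrene sulfonic acid resin (H+ form), MeOH/H2O, 0 °C; lyophilise
Reagents that add atoms: none
Why: Fluoride-driven Si–O cleavage of the four aryl silyl ethers under mildly acidic conditions that should spare the sulfate monoester and the air-sensitive catechols, followed by cation exchange of pyridinium for a proton.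

**Compound list**

1 | vanillin (4-hydroxy-3-methoxybenzaldehyde) | COc1cc(C=O)ccc1O | starting material
2 | 5-bromovanillin (3-bromo-4-hydroxy-5-methoxybenzaldehyde) | COc1cc(C=O)cc(Br)c1O | intermediate
3 | 2,3-dibromo-4-hydroxy-5-methoxybenzaldehyde | COc1cc(C=O)c(Br)c(Br)c1O | intermediate
4 | 2,3-dibromo-4,5-dihydroxybenzaldehyde | O=Cc1cc(O)c(O)c(Br)c1Br | intermediate
5 | 2,3-dibromo-4,5-bis(tert-butyldimethylsilyloxy)benzaldehyde | O=Cc1cc(O[Si](C)(C)C(C)(C)C)c(O[Si](C)(C)C(C)(C)C)c(Br)c1Br | intermediate
6 | trimethylsilylacetylene | C#C[Si](C)(C)C | starting material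
7 | racemic 1-[2,3-dibromo-4,5-bis(tert-butyldimethylsilyloxy)phenyl]-3-(trimethylsilyl)prop-2-yn-1-ol | OC(C#C[Si](C)(C)C)c1cc(O[Si](C)(C)C(C)(C)C)c(O[Si](C)(C)C(C)(C)C)c(Br)c1Br | intermediate
8 | but-3-yn-1-ol | C#CCCO | starting material
9 | racemic [3-(but-3-yn-1-yloxy)-3-[2,3-dibromo-4,5-bis(tert-butyldimethylsilyloxy)phenyl]prop-1-yn-1-yl]trimethylsilane | C#CCCOC(C#C[Si](C)(C)C)c1cc(O[Si](C)(C)C(C)(C)C)c(O[Si](C)(C)C(C)(C)C)c(Br)c1Br | intermediate
10 | carbon monoxide | [C-]#[O+] | starting material
11 | tert-butyldimethylsilane | C[SiH](C)C(C)(C)C | starting material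
12 | racemic 1-[2,3-dibromo-4,5-bis(tert-butyldimethylsilyloxy)phenyl]-6,7-bis(tert-butyldimethylsilyloxy)-8-(trimethylsilyl)isochroman | CC(C)(C)[Si](C)(C)Oc1cc2c(c([Si](C)(C)C)c1O[Si](C)(C)C(C)(C)C)C(c1cc(O[Si](C)(C)C(C)(C)C)c(O[Si](C)(C)C(C)(C)C)c(Br)c1Br)OCC2 | intermediate
13 | racemic 8-bromo-1-[2,3-dibromo-4,5-bis(tert-butyldimethylsilyloxy)phenyl]-6,7-bis(tert-butyldimethylsilyloxy)isochroman | CC(C)(C)[Si](C)(C)Oc1cc2c(c(Br)c1O[Si](C)(C)C(C)(C)C)C(c1cc(O[Si](C)(C)C(C)(C)C)c(O[Si](C)(C)C(C)(C)C)c(Br)c1Br)OCC2 | intermediate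
14 | 2-[3-bromo-2-[2,3-dibromo-4,5-bis(tert-butyldimethylsilyloxy)benzyl]-4,5-bis(tert-butyldimethylsilyloxy)phenyl]ethanol | OCCc1cc(O[Si](C)(C)C(C)(C)C)c(O[Si](C)(C)C(C)(C)C)c(Br)c1Cc1cc(O[Si](C)(C)C(C)(C)C)c(O[Si](C)(C)C(C)(C)C)c(Br)c1Br | intermediate
15 | pyridinium 2-[3-bromo-2-[2,3-dibromo-4,5-bis(tert-butyldimethylsilyloxy)benzyl]-4,5-bis(tert-butyldimethylsilyloxy)phenyl]ethyl sulfate | [O-]S(=O)(=O)OCCc1cc(O[Si](C)(C)C(C)(C)C)c(O[Si](C)(C)C(C)(C)C)c(Br)c1Cc1cc(O[Si](C)(C)C(C)(C)C)c(O[Si](C)(C)C(C)(C)C)c(Br)c1Br.c1cc[nH+]cc1 | intermediate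
16 | pyridinium 2-[3-bromo-2-(2,3-dibromo-4,5-dihydroxybenzyl)-4,5-dihydroxyphenyl]ethyl sulfate | [O-]S(=O)(=O)OCCc1cc(O)c(O)c(Br)c1Cc1cc(O)c(O)c(Br)c1Br.c1cc[nH+]cc1 | intermediate
17 | 2-[3-bromo-2-(2,3-dibromo-4,5-dihydroxybenzyl)-4,5-dihydroxyphenyl]ethyl hydrogen sulfate | O=S(=O)(O)OCCc1cc(O)c(O)c(Br)c1Cc1cc(O)c(O)c(Br)c1Br | target

**Count and risks**

Total steps: 10. Longest linear sequence: 10 steps (vanillin 1 to target 17).

Step 6 (proposed new method). The process at risk is hydrosilylation of the terminal alkyne outrunning silylation and coupling of CO, or the hindered silylalkyne failing to enter the ruthenacycle, the six-membered tether closing more slowly than the known five-membered case. The fallback uses known chemistry, sets out from aldehyde 3 and returns at alcohol 14. Acid-catalysed oxa-Pictet–Spengler condensation of 3 with commercial 2-(4-hydroxy-3-methoxyphenyl)ethanol (p-TsOH, toluene/MeOH, warm) should close the pyran ring para to the methoxy group and give racemic 1-(2,3-dibromo-4-hydroxy-5-methoxyphenyl)-6-methoxyisochroman-7-ol F1. NBS at 0 °C should brominate the only open position ortho to a free phenol and give racemic 8-bromo-1-(2,3-dibromo-4-hydroxy-5-methoxyphenyl)-6-methoxyisochroman-7-ol F2. Et3SiH/TFA should open the doubly benzylic ether to 2-bromo-3-(2,3-dibromo-4-hydroxy-5-methoxybenzyl)-4-(2-hydroxyethyl)-6-methoxyphenol F3. BBr3 at low temperature should cleave both methyl ethers to 3-bromo-4-(2,3-dibromo-4,5-dihydroxybenzyl)-5-(2-hydroxyethyl)benzene-1,2-diol F4. Excess TBSCl/imidazole should give the pentakis(tert-butyldimethylsilyl) ether F5, and AcOH/THF/H2O should remove the primary alkyl silyl ether faster than the aryl ones and deliver 14.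

Step 5. The process at risk is Meyer–Schuster rearrangement or self-etherification of the ionised propargylic alcohol, or acid-induced loss of the aryl silyl ethers before the external alcohol captures the cation. The fallback forms the C–C bond on an oxocarbenium ion instead of the C–O bond on a propargylic cation; it sets out from aldehyde 5, bypasses 7 and returns at diyne 9. Acetalisation of 5 with excess but-3-yn-1-ol (p-TsOH cat., benzene, azeotropic water removal) should give 2,3-dibromo-4,5-bis(tert-butyldimethylsilyloxy)benzaldehyde bis(but-3-yn-1-yl) acetal F6. Acid-promoted alkynylation of this acetal with potassium (trimethylsilylethynyl)trifluoroborate, K[Me3SiC≡CBF3] (HBF4·OEt2 cat., MeCN, 0 °C), should replace one butynyloxy group by the silylalkyne and give 9.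

Step 8. The process at risk is erosion of the aryl silyl ethers in TFA and recapture of the cation by the pendant alcohol competing with hydride transfer. The fallback avoids Brønsted acid by activating the silane instead of the ether; it sets out from 13 and returns at 14. B(C6F5)3 (5 mol%) with Et3SiH (1.1 equiv) in CH2Cl2 at –40 °C → rt should cleave the benzhydryl C–O bond through a silyloxonium ion and give the triethylsilyl ether of 14, triethyl[2-[3-bromo-2-[2,3-dibromo-4,5-bis(tert-butyldimethylsilyloxy)benzyl]-4,5-bis(tert-butyldimethylsilyloxy)phenyl]ethoxy]silane F7. AcOH/THF/H2O should then remove the primary triethylsilyl group selectively and give 14.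

**Further compounds**

F1 | step 6 | racemic 1-(2,3-dibromo-4-hydroxy-5-methoxyphenyl)-6-methoxyisochroman-7-ol | COc1cc2c(cc1O)C(c1cc(OC)c(O)c(Br)c1Br)OCC2
F2 | step 6 | racemic 8-bromo-1-(2,3-dibromo-4-hydroxy-5-methoxyphenyl)-6-methoxyisochroman-7-ol | COc1cc2c(c(Br)c1O)C(c1cc(OC)c(O)c(Br)c1Br)OCC2
F3 | step 6 | 2-bromo-3-(2,3-dibromo-4-hydroxy-5-methoxybenzyl)-4-(2-hydroxyethyl)-6-methoxyphenol | COc1cc(CCO)c(Cc2cc(OC)c(O)c(Br)c2Br)c(Br)c1O
F4 | step 6 | 3-bromo-4-(2,3-dibromo-4,5-dihydroxybenzyl)-5-(2-hydroxyethyl)benzene-1,2-diol | OCCc1cc(O)c(O)c(Br)c1Cc1cc(O)c(O)c(Br)c1Br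
F5 | step 6 | pentakis(tert-butyldimethylsilyl) ether of F4 | CC(C)(C)[Si](C)(C)OCCc1cc(O[Si](C)(C)C(C)(C)C)c(O[Si](C)(C)C(C)(C)C)c(Br)c1Cc1cc(O[Si](C)(C)C(C)(C)C)c(O[Si](C)(C)C(C)(C)C)c(Br)c1Br
F6 | step 5 | 2,3-dibromo-4,5-bis(tert-butyldimethylsilyloxy)benzaldehyde bis(but-3-yn-1-yl) acetal | C#CCCOC(OCCC#C)c1cc(O[Si](C)(C)C(C)(C)C)c(O[Si](C)(C)C(C)(C)C)c(Br)c1Br
F7 | step 8 | triethylsilyl ether of 14 | CC[Si](CC)(CC)OCCc1cc(O[Si](C)(C)C(C)(C)C)c(O[Si](C)(C)C(C)(C)C)c(Br)c1Cc1cc(O[Si](C)(C)C(C)(C)C)c(O[Si](C)(C)C(C)(C)C)c(Br)c1Br
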